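The earlier runs and the new flask come from a simulation with made-up constants, and the scatter is random.

The substrate charged stays on the books: by the steps thought possible, what leaves the solid ends as target or other capture product, or waits in solution as starting material or intermediate. So in Friday's flask I watch the solid first.

| setting | Friday's | flask |
|---|---|---|
| solid substrate | 0.12 M | 0.12 M |
| first nucleophile | 0.060 M | 0.0600 M |
| second nucleophile | 0.18 M | 0.180 M |
| remark | the very flask that is asked about, followed so far |  |
| time |  | 20 min |

Friday's run (percent of the solid substrate charged)

| time / min | target / % | solid substrate / % |
|---|---|---|
| 1.00 | 5.9 | 81.7 |
| 1.50 | 9.6 | 73.4 |
| 2.50 | 16.1 | 57.3 |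
| 4.00 | 26.4 | 32.4 |
| 8.00 | 38.2 | 0 |
| 12.0 | 37.9 | 0 |

(each reading ± 0.3 percentage points)

- solid substrate is a solid; its amount is given per volume of the solution
- what is taken out of target is counted as made
- steps thought possible: second nucleophile + intermediate -> other capture product; solid substrate <-> starting material; starting material <-> intermediate; first nucleophile + intermediate -> target
- at the start none of the solid substrate is in solution
- additions bring no volume worth counting

- target, in percent of the solid substrate first charged, at 20 min
- what to do for the largest gain in target; "none" if nothing gains more than 2 percentage points (midnight / summer / dusk / none)
- target present, with what was taken out counted in, in percent of the solid substrate first charged, after summer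
- target present, with what was taken out counted in, in percent of the solid substrate first charged, after dusk

- midnight: at 20 min take out 90% of the target then present, then wait 20 min
- summer: at 20 min add first nucleophile, 100% of the amount charged, then wait 20 min
- dusk: change nothing and wait 20 min more

From 1.00 min to 4.00 min the solid falls steadily, and I read a drain of 0.0197 M min⁻¹. The clock ratio of this flask is 3.29: the solid that drain could remove by the time asked, over c(solid substrate) charged. While the drain holds, a ratio above one means the solid ends before the time asked; here I reckon it ends near 6.09 min.

Is one number enough? It says when the supply stops, not how high target stands. For that I have the readings, 38.2% and 37.9%, which differ by about the scatter, so I commit to about 38.1%. The later reading leaves 24.2% of the charged first nucleophile free. Its charge would allow 50.0% target, more than the plateau, so first nucleophile is not what ends target here; the solid, reading 0%, is the limiting reagent. Waiting or adding first nucleophile meets that reading and a flat target, and taking target out meets a step written one way, so I choose none.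

The forecast gives 38% now, none as best, 38% after summer and 38% after dusk, on the ground that “Nothing remains to convert”.

    second nucleophile + intermediate → other capture product (k = 240 M⁻¹ s⁻¹)
    solid substrate ⇌ starting material, rate k2*(cs2 - [starting material]) while solid is left; crystals form when [starting material] > cs2 (solubility = 16.0 mM, k = 0.0330 s⁻¹)
    starting material ⇌ intermediate (K = 0.0740, k = 0.0540 s⁻¹)
    first nucleophile + intermediate → target (k = 650 M⁻¹ s⁻¹)

The flask gives 38.2%, best none, with 38.2% after summer and 38.2% after dusk. What the ratio does not hold is the split, which at 10.0 min stands at 38.2% target against 61.8% other capture product. The clock ratio at that time is already 1.64, above one, and solid, starting material and intermediate stand at 0%, 0% and 0%. With 0.20 M of solid substrate and Friday's drain, the neighbouring flask has a ratio of 1.97, also above one; at 20.0 min its solid stands at 0% and its target at 29.5%.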